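**Retrosynthetic overview**
1. Both depside (aryl ester) C–O bonds are cut. Ring A acid 16 is joined last to the ring B C4 hydroxyl of didepside phenol 24, which comes from ring B acid 21 and the C4 hydroxyl of ring C.
2. Rings B and C are both taken from methyl orsellinate 17. Ring A is the only ring that is built, and it is finished before any ester link to it exists.
3. Feature used: ring A carries CO2R at C1, a free OH at C2, OMe at C4 (meta to the OH) and CH3 at C6. C2 is therefore read as a ketene carbonyl, C3–C4 as methoxyacetylene, C5 as a former diazo carbon and C6=C1 as the alkene of a 3-methyl enoate.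
4. Ring A comes from diazoketone 6 and methoxyacetylene 10 by vinylketene–alkyne benzannulation (C2–C3 and C4–C5, then C1–C2).
5. 6 is reached from 2,3-butanedione by Wittig olefination and detrifluoroacetylative diazo transfer. An acid chloride with diazomethane is avoided because diazomethane would add to the fumarate-like alkene.

Key step: step 5

Remark: the target holds no stereocentre. The only stereochemical element of the route is the E alkene of 3–6 and 11–13, which is set in step 1.

**Step 1**
Reactants: 1 2,3-butanedione; 2 benzyl (triphenylphosphoranylidene)acetate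
Product: 3 benzyl (E)-3-methyl-4-oxopent-2-enoate
Conditions: 1 (3 equiv), CH2Cl2, 0 °C → rt; chromatography
Reagents that add atoms: none
Why: Wittig olefination of an activated 1,2-diketone with a stabilised ylide should place the ester trans to the acetyl group (E), while the excess of volatile 1 and the lower electrophilicity of the enone carbonyl of 3 hold back a second olefination.

**Step 2**
Reactants: 3 benzyl (E)-3-methyl-4-oxopent-2-enoate
Product: 5 benzyl (E)-7,7,7-trifluoro-3-methyl-4,6-dioxohept-2-enoate, via lithium enolate 4 (not isolated)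
Conditions: LiN(SiMe3)2 (1.1 equiv), THF, −78 °C (3 added to the base); CF3CO2CH2CF3 (1.2 equiv), −78 °C, 10 min; 5% aq. HCl; crude 5 used at once
Reagents that add atoms: 2,2,2-trifluoroethyl trifluoroacetate, O=C(OCC(F)(F)F)C(F)(F)F
Why: Kinetic deprotonation at the acetyl CH3 (the only enolisable ketone position) and Claisen-type C-trifluoroacetylation form the activation stage of the detrifluoroacetylative diazo transfer established for enones, so no diazoalkane ever meets the electron-poor alkene.

**Step 3**
Reactants: 5 benzyl (E)-7,7,7-trifluoro-3-methyl-4,6-dioxohept-2-enoate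
Product: 6 benzyl (E)-5-diazo-3-methyl-4-oxopent-2-enoate
Conditions: 4-acetamidobenzenesulfonyl azide (p-ABSA, 1.5 equiv), Et3N (1.5 equiv), H2O (1 equiv), MeCN, rt; kept cold and dark, used promptly
Reagents that add atoms: 4-acetamidobenzenesulfonyl azide, CC(=O)Nc1ccc(cc1)S(=O)(=O)N=[N+]=[N-]
Why: Regitz-type deacylative diazo transfer, in which the diketonate attacks the sulfonyl azide and the adduct collapses with transfer of the trifluoroacetyl group to the sulfonamide nitrogen, leaves the terminal diazoketone with the alkene geometry untouched.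

**Step 4**
Reactants: 7 chloroacetaldehyde dimethyl acetal
Product: 10 methoxyacetylene, via 1-chloro-2-methoxyethene 8 (not isolated), via sodium methoxyacetylide 9 (not isolated)
Conditions: NaNH2 (3.1 equiv), liq. NH3, −33 °C; NH3 evaporated; sat. aq. NaCl, −70 °C → rt, distilled into a −78 °C trap; stored cold as a ClCH2CH2Cl solution
Reagents that add atoms: none
Why: Double base-induced β-elimination (methanol, then HCl) is the standard preparation of alkoxyacetylenes from chloroacetals, and the third equivalent of amide stores the alkyne as its sodium salt until the aqueous quench.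

**Step 5**
Reactants: 6 benzyl (E)-5-diazo-3-methyl-4-oxopent-2-enoate; 10 methoxyacetylene
Product: 15 benzyl 2-hydroxy-4-methoxy-6-methylbenzoate, via vinylketene 11 (not isolated), via vinylcyclobutenone 12 (not isolated), via dienylketene 13 (not isolated), via cyclohexadienone 14 (not isolated)
Conditions: hν (254 nm, quartz, closed vessel), 10 (5 equiv), degassed ClCH2CH2Cl, 0–5 °C, 6 added slowly by syringe pump (final 0.02 M); excess 10 vented; then reflux (83 °C), 3 h
Reagents that add atoms: none
Why: Light expels N2 from 6 and the alkenyl group shifts to the former diazo carbon (photochemical Wolff rearrangement, making C5–C6) to give vinylketene 11, whose carbonyl carbon (future C2) is attacked by the nucleophilic unsubstituted carbon of 10 (C3) while the methoxy-bearing carbon (C4) bonds to the ketene α-carbon (C5), a (2+2) cycloaddition that gives 12. Four-electron electrocyclic opening of 12 (C2–C5 cleavage, by light or on heating, and reversible, so that the isomer with the alkenyl group turned away from the ketene is recycled) gives dienylketene 13, ring A closes by a six-electron disrotatory electrocyclisation that joins the ketene carbon C2 to the ester-bearing terminus C1, and enolisation of 14 delivers the phenol. The closest known reaction type is the Danheiser benzannulation in its second-generation form (unsaturated α-diazoketone, photochemical Wolff rearrangement, alkoxyalkyne partner); the ester on the alkene terminus is a new substituent within that substrate class, and it should make the ketene more electrophilic toward the ynol ether without changing the pericyclic steps. No stereocentre has to be controlled, since the sp3 carbons of 12 and 14 vanish on aromatisation. The step needs regioselectivity in the (2+2) event, which the polarisation of the ynol ether secures (C2–OH and C4–OMe end up meta), and it needs the ketene adduct to close on C5 and not on the ester-bearing carbon or the ester oxygen, which is secured by approach of 10 from the hydrogen side of the ketene and by the E alkene that holds the ester away from the ketene carbon and puts H, not CO2Bn, on the inside of the closing triene. Slow addition of 6 at high dilution into excess 10 keeps the diazo group from adding as a dipole to the electron-poor alkene of a second molecule, and irradiation at 0–5 °C keeps the volatile alkyne in solution and defers phenol formation until no ketene is left to acylate it.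

**Step 6**
Reactants: 15 benzyl 2-hydroxy-4-methoxy-6-methylbenzoate
Product: 16 2-hydroxy-4-methoxy-6-methylbenzoic acid (everninic acid)
Conditions: H2 (1 atm), 10% Pd/C, EtOAc, rt
Reagents that add atoms: none
Why: Catalytic hydrogenolysis of the benzyl ester frees the acid under neutral conditions at room temperature, avoiding the base and heat that would invite decarboxylation of this o-hydroxy acid.

**Step 7**
Reactants: 17 methyl orsellinate (methyl 2,4-dihydroxy-6-methylbenzoate)
Product: 18 methyl 4-(benzyloxy)-2-hydroxy-6-methylbenzoate
Conditions: BnBr (1.05 equiv), K2CO3 (1.1 equiv), acetone, reflux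
Reagents that add atoms: benzyl bromide, BrCc1ccccc1
Why: In this Williamson etherification the C2 hydroxyl is hydrogen-bonded to and flanked by the ester, so one equivalent of halide with a weak base should alkylate only the C4 hydroxyl.

**Step 8**
Reactants: 18 methyl 4-(benzyloxy)-2-hydroxy-6-methylbenzoate
Product: 19 methyl 4-(benzyloxy)-2-methoxy-6-methylbenzoate
Conditions: MeI (3 equiv), K2CO3 (2 equiv), DMF, 50 °C
Reagents that add atoms: iodomethane, CI
Why: Williamson etherification with excess iodomethane in a dipolar aprotic solvent overcomes the hydrogen bond of the one remaining phenol and installs the ring B C2 methoxy group.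

**Step 9**
Reactants: 19 methyl 4-(benzyloxy)-2-methoxy-6-methylbenzoate
Product: 21 4-(benzyloxy)-2-methoxy-6-methylbenzoic acid, via potassium carboxylate 20 (not isolated)
Conditions: KOH (5 equiv), DMSO–H2O (4:1), 100 °C; then 2 M HCl, 0 °C
Reagents that add atoms: potassium hydroxide, [K+].[OH-]
Why: Saponification of the di-ortho-substituted ester needs poorly solvated hydroxide at high temperature, both ethers are inert to it, and no free ortho or para hydroxyl is present to promote decarboxylation.

**Step 10**
Reactants: 21 4-(benzyloxy)-2-methoxy-6-methylbenzoic acid; 17 methyl orsellinate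
Product: 23 methyl 4-{[4-(benzyloxy)-2-methoxy-6-methylbenzoyl]oxy}-2-hydroxy-6-methylbenzoate, via mixed anhydride 22 (not isolated)
Conditions: (CF3CO)2O (5 equiv), PhMe, rt
Reagents that add atoms: none
Why: Mixed-anhydride esterification with trifluoroacetic anhydride is the standard depside condensation; the hindered electron-rich aroyl group is transferred readily, and the free C4 hydroxyl of 17 should react in preference to the chelated C2 hydroxyl.

**Step 11**
Reactants: 23 methyl 4-{[4-(benzyloxy)-2-methoxy-6-methylbenzoyl]oxy}-2-hydroxy-6-methylbenzoate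
Product: 24 methyl 2-hydroxy-4-[(4-hydroxy-2-methoxy-6-methylbenzoyl)oxy]-6-methylbenzoate
Conditions: H2 (1 atm), 10% Pd/C, EtOAc, rt
Reagents that add atoms: none
Why: Catalytic hydrogenolysis removes the aryl benzyl ether and leaves the aryl ester link, the methyl ester and the methyl ether untouched.

**Step 12**
Reactants: 16 2-hydroxy-4-methoxy-6-methylbenzoic acid; 24 methyl 2-hydroxy-4-[(4-hydroxy-2-methoxy-6-methylbenzoyl)oxy]-6-methylbenzoate
Product: 26 methyl 2-hydroxy-4-({4-[(2-hydroxy-4-methoxy-6-methylbenzoyl)oxy]-2-methoxy-6-methylbenzoyl}oxy)-6-methylbenzoate (CNP0357736.0), via mixed anhydride 25 (not isolated)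
Conditions: (CF3CO)2O (5 equiv), PhMe, 0 °C → rt; aq. NaHCO3 wash
Reagents that add atoms: none
Why: The same mixed-anhydride depside condensation should acylate the only unchelated phenol (ring B C4–OH), since the C2 hydroxyls of rings A and C are hydrogen-bonded and flanked by their carbonyl groups and any transient aryl trifluoroacetate is cleaved in the bicarbonate wash.

**Compound list**
1 | 2,3-butanedione | CC(=O)C(C)=O | starting material
2 | benzyl (triphenylphosphoranylidene)acetate | O=C(C=P(c1ccccc1)(c1ccccc1)c1ccccc1)OCc1ccccc1 | starting material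
3 | benzyl (E)-3-methyl-4-oxopent-2-enoate | CC(=O)/C(C)=C/C(=O)OCc1ccccc1 | intermediate
4 | lithium enolate of 3 (deprotonated at the acetyl CH3) | [Li+].C=C([O-])/C(C)=C/C(=O)OCc1ccccc1 | intermediate
5 | benzyl (E)-7,7,7-trifluoro-3-methyl-4,6-dioxohept-2-enoate (drawn as the diketone) | O=C(CC(=O)C(F)(F)F)/C(C)=C/C(=O)OCc1ccccc1 | intermediate
6 | benzyl (E)-5-diazo-3-methyl-4-oxopent-2-enoate | [N-]=[N+]=CC(=O)/C(C)=C/C(=O)OCc1ccccc1 | intermediate
7 | chloroacetaldehyde dimethyl acetal | COC(CCl)OC | starting material
8 | 1-chloro-2-methoxyethene (geometry not defined) | COC=CCl | intermediate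
9 | sodium methoxyacetylide | [Na+].[C-]#COC | intermediate
10 | methoxyacetylene | C#COC | intermediate
11 | benzyl (2E)-3-methyl-5-oxopenta-2,4-dienoate (vinylketene) | O=C=C/C(C)=C/C(=O)OCc1ccccc1 | intermediate
12 | benzyl (E)-3-(2-methoxy-4-oxocyclobut-2-en-1-yl)but-2-enoate (racemic) | COC1=CC(=O)C1/C(C)=C/C(=O)OCc2ccccc2 | intermediate
13 | benzyl (2E,4E)-5-methoxy-3-methyl-7-oxohepta-2,4,6-trienoate (dienylketene, ketene cis to the enoate arm) | O=C=C/C(OC)=C\C(C)=C\C(=O)OCc1ccccc1 | intermediate
14 | benzyl 4-methoxy-2-methyl-6-oxocyclohexa-2,4-diene-1-carboxylate (racemic) | COC1=CC(=O)C(C(=O)OCc2ccccc2)C(C)=C1 | intermediate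
15 | benzyl 2-hydroxy-4-methoxy-6-methylbenzoate | COc1cc(C)c(C(=O)OCc2ccccc2)c(O)c1 | intermediate
16 | 2-hydroxy-4-methoxy-6-methylbenzoic acid | COc1cc(C)c(C(=O)O)c(O)c1 | intermediate
17 | methyl orsellinate | COC(=O)c1c(C)cc(O)cc1O | starting material
18 | methyl 4-(benzyloxy)-2-hydroxy-6-methylbenzoate | COC(=O)c1c(C)cc(OCc2ccccc2)cc1O | intermediate
19 | methyl 4-(benzyloxy)-2-methoxy-6-methylbenzoate | COC(=O)c1c(C)cc(OCc2ccccc2)cc1OC | intermediate
20 | potassium 4-(benzyloxy)-2-methoxy-6-methylbenzoate | [K+].COc1cc(OCc2ccccc2)cc(C)c1C([O-])=O | intermediate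
21 | 4-(benzyloxy)-2-methoxy-6-methylbenzoic acid | COc1cc(OCc2ccccc2)cc(C)c1C(=O)O | intermediate
22 | 4-(benzyloxy)-2-methoxy-6-methylbenzoic trifluoroacetic anhydride | COc1cc(OCc2ccccc2)cc(C)c1C(=O)OC(=O)C(F)(F)F | intermediate
23 | methyl 4-{[4-(benzyloxy)-2-methoxy-6-methylbenzoyl]oxy}-2-hydroxy-6-methylbenzoate | COC(=O)c1c(C)cc(OC(=O)c2c(C)cc(OCc3ccccc3)cc2OC)cc1O | intermediate
24 | methyl 2-hydroxy-4-[(4-hydroxy-2-methoxy-6-methylbenzoyl)oxy]-6-methylbenzoate | COC(=O)c1c(C)cc(OC(=O)c2c(C)cc(O)cc2OC)cc1O | intermediate
25 | 2-hydroxy-4-methoxy-6-methylbenzoic trifluoroacetic anhydride | COc1cc(C)c(C(=O)OC(=O)C(F)(F)F)c(O)c1 | intermediate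
26 | methyl 2-hydroxy-4-({4-[(2-hydroxy-4-methoxy-6-methylbenzoyl)oxy]-2-methoxy-6-methylbenzoyl}oxy)-6-methylbenzoate | COC(=O)c1c(C)cc(OC(=O)c2c(C)cc(OC(=O)c3c(C)cc(OC)cc3O)cc2OC)cc1O | target

**Total step count:** 12
**Longest linear sequence:** 6 steps (1, 2, 3, 5, 6, 12; the arm 7, 8, 9, 10, 11, 12 is equally long)

**Steps most likely to fail**

**Step 5.**
- Light may isomerise the E alkene before or after loss of nitrogen, after which the ketene can close on the ester oxygen.
- The diazo carbon may add as a dipole to the electron-poor alkene of a second molecule.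
- The ketene/ynol ether adduct may collapse at the vinylogous, ester-bearing carbon instead of the ketene α-carbon, which would exchange the places of hydroxyl and methoxy relative to the ester.
- Fallback: it sets out from 17 and returns at 16, so ring A is then bought rather than built. The unchelated C4 hydroxyl of 17 is methylated with one equivalent of MeI and K2CO3 in acetone to give methyl 2-hydroxy-4-methoxy-6-methylbenzoate F1. KOH in aqueous DMSO converts F1 to dipotassium 4-methoxy-6-methyl-2-oxidobenzoate F2, and cold acidification gives 16.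

**Step 2.**
- Enolate 4 may add in Michael fashion to unreacted 3.
- The base may deprotonate the C3 methyl group (γ to the ester).
- The base may add to the doubly activated alkene.
- Fallback: it sets out from 3 and returns at 6 without any strong base or acyl activation. Acid-mediated α'-bromination of 3 with PhNMe3Br3 in THF at 0 °C, to which the electron-poor alkene is inert, gives benzyl (E)-5-bromo-3-methyl-4-oxopent-2-enoate F3. N,N'-ditosylhydrazine and DBU in THF at 0 °C alkylate at nitrogen to give benzyl (E)-5-[1,2-bis(4-methylphenylsulfonyl)hydrazinyl]-3-methyl-4-oxopent-2-enoate F4. F4 loses two sulfinate groups in the same flask to give 6.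

**Step 12.**
- The activated ring A acid may be acylated at its own free C2 hydroxyl (self-condensation).
- The acidic medium may exchange the existing B–C ester link.
- 16 may decarboxylate before it couples.
- Fallback: it sets out from 15 and returns at 26, masking the ring A hydroxyl during the coupling.
  - 15 is benzylated (BnBr, K2CO3, DMF) to benzyl 2-(benzyloxy)-4-methoxy-6-methylbenzoate F5.
  - KOH in aqueous DMSO gives potassium 2-(benzyloxy)-4-methoxy-6-methylbenzoate F6, and acidification gives 2-(benzyloxy)-4-methoxy-6-methylbenzoic acid F7.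
  - (CF3CO)2O in toluene forms 2-(benzyloxy)-4-methoxy-6-methylbenzoic trifluoroacetic anhydride F8. F8 acylates 24 to give methyl 4-[(4-{[2-(benzyloxy)-4-methoxy-6-methylbenzoyl]oxy}-2-methoxy-6-methylbenzoyl)oxy]-2-hydroxy-6-methylbenzoate F9.
  - Hydrogenolysis of F9 (H2, Pd/C, EtOAc) gives 26.

**Further compounds**
F1 | step 5 | methyl 2-hydroxy-4-methoxy-6-methylbenzoate | COC(=O)c1c(C)cc(OC)cc1O
F2 | step 5 | dipotassium 4-methoxy-6-methyl-2-oxidobenzoate | [K+].[K+].COc1cc(C)c(C([O-])=O)c([O-])c1
F3 | step 2 | benzyl (E)-5-bromo-3-methyl-4-oxopent-2-enoate | O=C(CBr)/C(C)=C/C(=O)OCc1ccccc1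
F4 | step 2 | benzyl (E)-5-[1,2-bis(4-methylphenylsulfonyl)hydrazinyl]-3-methyl-4-oxopent-2-enoate | Cc1ccc(cc1)S(=O)(=O)NN(CC(=O)/C(C)=C/C(=O)OCc1ccccc1)S(=O)(=O)c1ccc(C)cc1
F5 | step 12 | benzyl 2-(benzyloxy)-4-methoxy-6-methylbenzoate | COc1cc(C)c(C(=O)OCc2ccccc2)c(OCc2ccccc2)c1
F6 | step 12 | potassium 2-(benzyloxy)-4-methoxy-6-methylbenzoate | [K+].COc1cc(C)c(C([O-])=O)c(OCc2ccccc2)c1
F7 | step 12 | 2-(benzyloxy)-4-methoxy-6-methylbenzoic acid | COc1cc(C)c(C(=O)O)c(OCc2ccccc2)c1
F8 | step 12 | 2-(benzyloxy)-4-methoxy-6-methylbenzoic trifluoroacetic anhydride | COc1cc(C)c(C(=O)OC(=O)C(F)(F)F)c(OCc2ccccc2)c1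
F9 | step 12 | methyl 4-[(4-{[2-(benzyloxy)-4-methoxy-6-methylbenzoyl]oxy}-2-methoxy-6-methylbenzoyl)oxy]-2-hydroxy-6-methylbenzoate | COC(=O)c1c(C)cc(OC(=O)c2c(C)cc(OC(=O)c3c(C)cc(OC)cc3OCc4ccccc4)cc2OC)cc1O
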